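Assumption: the target has no stereocentre and no stereogenic double bond, so it is achiral; "single enantiomer" is taken to mean this one constitution and no asymmetric step is needed.

## Retrosynthetic overview

1. Target 22 ⇐ bis-MOM benzil 21 by one global acetal cleavage.
2. Key step: both C–C bonds of the 1,2-dione are made in one pot from aryllithium 17, the oxalyl dication equivalent 15 and aryllithium 19. The usual deoxybenzoin (Friedel–Crafts/Hoesch) plus SeO2 route is avoided.
3. Aryllithium 17 ⇐ ortho-lithiation of chromene 14 at its last aromatic C–H; 14 ⇐ chromanone 11 by reduction and dehydration.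
4. Chromanone 11 ⇐ Kabbe annulation of acetophenone 8 with acetone; the acetyl carbon becomes C4, which fixes OMe at C5 and O at C7.
5. Prenyl group ⇐ chelation-directed Claisen rearrangement of ether 5. Ring order: benzene ring A bought (4), pyranone ring in step 5, 2H-pyran in step 7, ring B bought (16).

## Route

Step 1
Reactants: 1 2-methylbut-3-en-2-ol
Product: 3 tert-butyl (2-methylbut-3-en-2-yl) carbonate, via lithium 2-methylbut-3-en-2-olate 2 (not isolated)
Conditions: n-BuLi, THF, 0 °C; then Boc2O, 0 °C → rt; H2O work-up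
Reagents that add atoms: di-tert-butyl dicarbonate (Boc2O), CC(C)(C)OC(=O)OC(=O)OC(C)(C)C
Why: Nucleophilic acyl substitution of Boc2O by the tertiary lithium alkoxide gives the mixed carbonate needed as the π-allyl precursor.

Step 2
Reactants: 4 1-(2,4-dihydroxy-6-methoxyphenyl)ethanone; 3 tert-butyl (2-methylbut-3-en-2-yl) carbonate
Product: 5 1-{2-hydroxy-6-methoxy-4-[(2-methylbut-3-en-2-yl)oxy]phenyl}ethanone
Conditions: 3 (1.3 equiv), Pd(PPh3)4 (3 mol%), THF, 0 °C → rt
Reagents that add atoms: none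
Why: Tsuji–Trost decarboxylative O-allylation, in which the free, more acidic 4-OH (the 2-OH is hydrogen-bonded to the acetyl group) attacks the more substituted end of the π-prenyl-palladium complex under kinetic control to give the tertiary ether.

Step 3
Reactants: 5 1-{2-hydroxy-6-methoxy-4-[(2-methylbut-3-en-2-yl)oxy]phenyl}ethanone
Product: 7 1-[2,4-dihydroxy-6-methoxy-3-(3-methylbut-2-en-1-yl)phenyl]ethanone, via Claisen ortho-dienone 6 (not isolated)
Conditions: m-xylene, 130 °C, sealed tube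
Reagents that add atoms: none
Why: Aromatic Claisen [3,3] rearrangement turns the tertiary allyl ether into a linear prenyl group, and the acetyl-chelated 2-OH fixes C3–C4 double-bond character so the shift goes to C3 (between the two oxygens) and not C5, before dienone 6 enolises back to the phenol.

Step 4
Reactants: 7 1-[2,4-dihydroxy-6-methoxy-3-(3-methylbut-2-en-1-yl)phenyl]ethanone
Product: 8 1-[2-hydroxy-6-methoxy-4-(methoxymethoxy)-3-(3-methylbut-2-en-1-yl)phenyl]ethanone
Conditions: MOMCl (1.1 equiv), i-Pr2NEt, CH2Cl2, 0 °C → rt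
Reagents that add atoms: chloromethyl methyl ether (MOMCl), COCCl
Why: Selective O-alkylation (Williamson-type acetal formation) of the non-chelated 4-OH, which installs the directing group for the later ortho-lithiation and leaves the 2-OH free for ring closure.

Step 5
Reactants: 8 1-[2-hydroxy-6-methoxy-4-(methoxymethoxy)-3-(3-methylbut-2-en-1-yl)phenyl]ethanone; 9 acetone
Product: 11 5-methoxy-7-(methoxymethoxy)-2,2-dimethyl-8-(3-methylbut-2-en-1-yl)-2,3-dihydro-4H-chromen-4-one, via aldol enone 10 (not isolated)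
Conditions: pyrrolidine (0.5 equiv), acetone/EtOH, 4 Å MS, reflux
Reagents that add atoms: none
Why: Kabbe chromanone synthesis (enamine-mediated aldol condensation, then intramolecular oxa-Michael addition), in which only the OH ortho to the acetyl group can close the ring, so OMe ends at C5, OMOM at C7 and prenyl at C8.

Step 6
Reactants: 11 5-methoxy-7-(methoxymethoxy)-2,2-dimethyl-8-(3-methylbut-2-en-1-yl)-2,3-dihydro-4H-chromen-4-one
Product: 12 5-methoxy-7-(methoxymethoxy)-2,2-dimethyl-8-(3-methylbut-2-en-1-yl)-3,4-dihydro-2H-chromen-4-ol (racemic)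
Conditions: NaBH4, MeOH/THF, 0 °C → rt
Reagents that add atoms: none
Why: Borohydride 1,2-reduction of the aryl ketone; the new C4 stereocentre is racemic and is destroyed in step 7.

Step 7
Reactants: 12 5-methoxy-7-(methoxymethoxy)-2,2-dimethyl-8-(3-methylbut-2-en-1-yl)-3,4-dihydro-2H-chromen-4-ol (racemic)
Product: 14 5-methoxy-7-(methoxymethoxy)-2,2-dimethyl-8-(3-methylbut-2-en-1-yl)-2H-chromene, via benzylic mesylate 13 (not isolated)
Conditions: MsCl, Et3N (3 equiv), CH2Cl2, 0 °C → rt
Reagents that add atoms: none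
Why: Mesylation then E1-type elimination, since the benzylic mesylate with three ortho/para oxygen donors ionises readily and loses H-3 to give the conjugated chromene under basic conditions that spare the MOM ether and the prenyl group.

Step 8
Reactants: 14 5-methoxy-7-(methoxymethoxy)-2,2-dimethyl-8-(3-methylbut-2-en-1-yl)-2H-chromene; 15 N,N'-dimethoxy-N,N'-dimethyloxamide; 16 1-bromo-4-(methoxymethoxy)benzene
Product: 21 1-[5-methoxy-7-(methoxymethoxy)-2,2-dimethyl-8-(3-methylbut-2-en-1-yl)-2H-chromen-6-yl]-2-[4-(methoxymethoxy)phenyl]ethane-1,2-dione, via C6-aryllithium 17 (not isolated), via mono-adduct lithium hemiaminolate 18 (not isolated), via 4-(methoxymethoxy)phenyllithium 19 (not isolated), via bis-adduct dilithium salt 20 (not isolated)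
Conditions: 14, n-BuLi (1.05 equiv), THF, 0 °C, 1 h; cannulate into 15 (1.05 equiv), THF, −78 °C; then 19 [from 16 (1.5 equiv), n-BuLi, THF, −78 °C], −78 → 0 °C; then H2O
Reagents that add atoms: none
Why: Directed ortho-metalation removes the only remaining aryl hydrogen (flanked by OMe and OMOM), the aryllithium adds once to the bis-Weinreb oxamide to give an N,O-chelated tetrahedral adduct that masks the first carbonyl, the second aryllithium adds to the remaining Weinreb amide, and hydrolysis releases the 1,2-dione (sequential Weinreb ketone synthesis on an oxalyl dication equivalent).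

Step 9
Reactants: 21 1-[5-methoxy-7-(methoxymethoxy)-2,2-dimethyl-8-(3-methylbut-2-en-1-yl)-2H-chromen-6-yl]-2-[4-(methoxymethoxy)phenyl]ethane-1,2-dione
Product: 22 1-[7-hydroxy-5-methoxy-2,2-dimethyl-8-(3-methylbut-2-en-1-yl)-2H-chromen-6-yl]-2-(4-hydroxyphenyl)ethane-1,2-dione (Derrisdione A)
Conditions: HCl (cat., 1 M in MeOH), MeOH, rt → 40 °C
Reagents that add atoms: none
Why: Acid-catalysed transacetalisation removes both MOM ethers (the one ortho to the ketone is carbonyl-assisted), and the mild methanolic conditions and the electron-poor, hydrogen-bonded 7-OH disfavour cyclisation onto the prenyl group; no stereocentre is involved.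

## Compound list

1 | 2-methylbut-3-en-2-ol | CC(C)(O)C=C | starting material
2 | lithium 2-methylbut-3-en-2-olate | CC(C)(O[Li])C=C | intermediate (not isolated)
3 | tert-butyl (2-methylbut-3-en-2-yl) carbonate | CC(C)(C)OC(=O)OC(C)(C)C=C | intermediate
4 | 1-(2,4-dihydroxy-6-methoxyphenyl)ethanone (2',4'-dihydroxy-6'-methoxyacetophenone) | CC(=O)c1c(O)cc(O)cc1OC | starting material
5 | 1-{2-hydroxy-6-methoxy-4-[(2-methylbut-3-en-2-yl)oxy]phenyl}ethanone | CC(=O)c1c(O)cc(OC(C)(C)C=C)cc1OC | intermediate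
6 | 4-acetyl-5-hydroxy-3-methoxy-6-(3-methylbut-2-en-1-yl)cyclohexa-2,4-dien-1-one (racemic Claisen dienone) | CC(=O)C1=C(O)C(CC=C(C)C)C(=O)C=C1OC | intermediate (not isolated)
7 | 1-[2,4-dihydroxy-6-methoxy-3-(3-methylbut-2-en-1-yl)phenyl]ethanone | CC(=O)c1c(O)c(CC=C(C)C)c(O)cc1OC | intermediate
8 | 1-[2-hydroxy-6-methoxy-4-(methoxymethoxy)-3-(3-methylbut-2-en-1-yl)phenyl]ethanone | CC(=O)c1c(O)c(CC=C(C)C)c(OCOC)cc1OC | intermediate
9 | acetone | CC(C)=O | starting material
10 | 1-[2-hydroxy-6-methoxy-4-(methoxymethoxy)-3-(3-methylbut-2-en-1-yl)phenyl]-3-methylbut-2-en-1-one | CC(C)=CC(=O)c1c(O)c(CC=C(C)C)c(OCOC)cc1OC | intermediate (not isolated)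
11 | 5-methoxy-7-(methoxymethoxy)-2,2-dimethyl-8-(3-methylbut-2-en-1-yl)-2,3-dihydro-4H-chromen-4-one | COc1cc(OCOC)c(CC=C(C)C)c2OC(C)(C)CC(=O)c12 | intermediate
12 | 5-methoxy-7-(methoxymethoxy)-2,2-dimethyl-8-(3-methylbut-2-en-1-yl)-3,4-dihydro-2H-chromen-4-ol (racemic) | COc1cc(OCOC)c(CC=C(C)C)c2OC(C)(C)CC(O)c12 | intermediate
13 | 5-methoxy-7-(methoxymethoxy)-2,2-dimethyl-8-(3-methylbut-2-en-1-yl)-3,4-dihydro-2H-chromen-4-yl methanesulfonate (racemic) | COc1cc(OCOC)c(CC=C(C)C)c2OC(C)(C)CC(OS(C)(=O)=O)c12 | intermediate (not isolated)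
14 | 5-methoxy-7-(methoxymethoxy)-2,2-dimethyl-8-(3-methylbut-2-en-1-yl)-2H-chromene | COc1cc(OCOC)c(CC=C(C)C)c2OC(C)(C)C=Cc12 | intermediate
15 | N,N'-dimethoxy-N,N'-dimethyloxamide | CON(C)C(=O)C(=O)N(C)OC | starting material
16 | 1-bromo-4-(methoxymethoxy)benzene | COCOc1ccc(Br)cc1 | starting material
17 | [5-methoxy-7-(methoxymethoxy)-2,2-dimethyl-8-(3-methylbut-2-en-1-yl)-2H-chromen-6-yl]lithium | COc1c([Li])c(OCOC)c(CC=C(C)C)c2OC(C)(C)C=Cc12 | intermediate (not isolated)
18 | lithium 1-(chromen-6-yl)-1,2-bis[methoxy(methyl)amino]-2-oxoethan-1-olate, chromenyl as in 14 (racemic mono-adduct) | COc1c(C(O[Li])(N(C)OC)C(=O)N(C)OC)c(OCOC)c(CC=C(C)C)c2OC(C)(C)C=Cc12 | intermediate (not isolated)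
19 | [4-(methoxymethoxy)phenyl]lithium | COCOc1ccc([Li])cc1 | intermediate (not isolated)
20 | dilithium 1-(chromen-6-yl)-1,2-bis[methoxy(methyl)amino]-2-[4-(methoxymethoxy)phenyl]ethane-1,2-diolate, chromenyl as in 14 (diastereomer mixture) | COc1c(C(O[Li])(N(C)OC)C(O[Li])(N(C)OC)c3ccc(OCOC)cc3)c(OCOC)c(CC=C(C)C)c2OC(C)(C)C=Cc12 | intermediate (not isolated)
21 | 1-[5-methoxy-7-(methoxymethoxy)-2,2-dimethyl-8-(3-methylbut-2-en-1-yl)-2H-chromen-6-yl]-2-[4-(methoxymethoxy)phenyl]ethane-1,2-dione | COc1c(C(=O)C(=O)c3ccc(OCOC)cc3)c(OCOC)c(CC=C(C)C)c2OC(C)(C)C=Cc12 | intermediate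
22 | Derrisdione A, 1-[7-hydroxy-5-methoxy-2,2-dimethyl-8-(3-methylbut-2-en-1-yl)-2H-chromen-6-yl]-2-(4-hydroxyphenyl)ethane-1,2-dione (achiral) | COc1c2c(c(CC=C(C)C)c(O)c1C(=O)C(=O)c1ccc(O)cc1)OC(C)(C)C=C2 | target

## Step count and risk

Total step count: 9. Longest linear sequence: 9 steps (1 → 3 → 5 → 7 → 8 → 11 → 12 → 14 → 21 → 22), or 8 steps counted from acetophenone 4.

The three steps most likely to fail:

**Step 8 (one-pot lithiation and double addition to the oxamide).** The hindered aryllithium 17 may add sluggishly, the first tetrahedral adduct may collapse early and expose the ketone to over-addition, or the second addition may stall. The fallback sets out from 14 and comes back at 21. Lithiate 14 as before and quench with N-methoxy-N-methylacetamide to give the methyl ketone 1-[5-methoxy-7-(methoxymethoxy)-2,2-dimethyl-8-(3-methylbut-2-en-1-yl)-2H-chromen-6-yl]ethanone F1. Palladium-catalysed ketone α-arylation of F1 with bromide 16 (Pd2(dba)3, Xantphos, NaOt-Bu, toluene, 80 °C) gives the deoxybenzoin 1-[5-methoxy-7-(methoxymethoxy)-2,2-dimethyl-8-(3-methylbut-2-en-1-yl)-2H-chromen-6-yl]-2-[4-(methoxymethoxy)phenyl]ethanone F2. Base-mediated aerobic oxidation of the doubly activated CH2 (DABCO or Cs2CO3, O2, DMF, 60–90 °C) then gives 21; SeO2 is avoided because it would oxidise the prenyl group.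

**Step 3 (regiochemistry of the Claisen rearrangement, C3 against C5).** If the shift to C5 competes, the fallback sets out from 4 and comes back at 8. Protect first with MOMCl and i-Pr2NEt to give 1-[2-hydroxy-6-methoxy-4-(methoxymethoxy)phenyl]ethanone F3. Palladium-catalysed O-allylation of the remaining chelated OH with carbonate 3 (Pd(PPh3)4, THF, rt → 40 °C) gives 1-{2-methoxy-4-(methoxymethoxy)-6-[(2-methylbut-3-en-2-yl)oxy]phenyl}ethanone F4. On heating (m-xylene, 130 °C) the ortho-Claisen shift of F4 can reach only one hydrogen-bearing ortho carbon, the one between the two oxygens, and gives 8 directly.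

**Step 9 (acidic removal of both MOM groups next to an ortho-prenylphenol and a chromene).** If chroman formation or addition to the chromene competes, the fallback sets out from 14 and comes back at 22. Run the step 8 protocol with commercial (4-bromophenoxy)(tert-butyl)dimethylsilane in place of 16 to give 2-{4-[tert-butyl(dimethyl)silyloxy]phenyl}-1-[5-methoxy-7-(methoxymethoxy)-2,2-dimethyl-8-(3-methylbut-2-en-1-yl)-2H-chromen-6-yl]ethane-1,2-dione F5. The carbonyl-activated ortho-MOM ether is then removed under very mild conditions (cat. PPTS, MeOH, rt → 40 °C) to give 2-{4-[tert-butyl(dimethyl)silyloxy]phenyl}-1-[7-hydroxy-5-methoxy-2,2-dimethyl-8-(3-methylbut-2-en-1-yl)-2H-chromen-6-yl]ethane-1,2-dione F6. Buffered fluoride (TBAF/AcOH, THF, 0 °C) finally removes the silyl ether and gives 22 without strong acid.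

## Further compounds

F1 | step 8 | 1-[5-methoxy-7-(methoxymethoxy)-2,2-dimethyl-8-(3-methylbut-2-en-1-yl)-2H-chromen-6-yl]ethanone | COc1c(C(C)=O)c(OCOC)c(CC=C(C)C)c2OC(C)(C)C=Cc12
F2 | step 8 | 1-[5-methoxy-7-(methoxymethoxy)-2,2-dimethyl-8-(3-methylbut-2-en-1-yl)-2H-chromen-6-yl]-2-[4-(methoxymethoxy)phenyl]ethanone | COc1c(C(=O)Cc3ccc(OCOC)cc3)c(OCOC)c(CC=C(C)C)c2OC(C)(C)C=Cc12
F3 | step 3 | 1-[2-hydroxy-6-methoxy-4-(methoxymethoxy)phenyl]ethanone | CC(=O)c1c(O)cc(OCOC)cc1OC
F4 | step 3 | 1-{2-methoxy-4-(methoxymethoxy)-6-[(2-methylbut-3-en-2-yl)oxy]phenyl}ethanone | CC(=O)c1c(OC(C)(C)C=C)cc(OCOC)cc1OC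
F5 | step 9 | 2-{4-[tert-butyl(dimethyl)silyloxy]phenyl}-1-[5-methoxy-7-(methoxymethoxy)-2,2-dimethyl-8-(3-methylbut-2-en-1-yl)-2H-chromen-6-yl]ethane-1,2-dione | COc1c(C(=O)C(=O)c3ccc(O[Si](C)(C)C(C)(C)C)cc3)c(OCOC)c(CC=C(C)C)c2OC(C)(C)C=Cc12
F6 | step 9 | 2-{4-[tert-butyl(dimethyl)silyloxy]phenyl}-1-[7-hydroxy-5-methoxy-2,2-dimethyl-8-(3-methylbut-2-en-1-yl)-2H-chromen-6-yl]ethane-1,2-dione | COc1c(C(=O)C(=O)c3ccc(O[Si](C)(C)C(C)(C)C)cc3)c(O)c(CC=C(C)C)c2OC(C)(C)C=Cc12
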